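**Retrosynthetic overview** (labels: C1–C9 run from the carboxyl carbon through the dioxane, whose ring carbons are C3 and C6, to the alkene CH; the bicycle keeps naphthalene numbers)

1. Target 30 ← ester 29 ← allylic alcohol 26 by reductive 1,3-transposition (allylic diazene), which moves the ring C2=C3 alkene into the exocyclic Z position; 26 ← alkyne 13 + dienal 22 (zinc alkynylide addition, then diimide).
2. Dienal 22 ← bromobenzene + lactone 15: Friedel–Crafts annulation builds the gem-dimethyl ring on the arene; Birch reduction later fixes both ring alkenes.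
3. Dioxane 13 ← silyl peroxide 9: the peroxide ring closes by SN2 opening of an enantiopure β-lactone (inverts C3); C6 is then corrected thermodynamically because the ethynyl group is much slimmer than methyl.
4. Key bond C6–O: cobalt-hydride hydrogen-atom transfer to 1,3-enyne 8 and O2 capture by the tertiary propargylic radical; 8 ← aldehyde 5 + propanoyl chloride (asymmetric ketene–aldehyde cycloaddition sets C2 and C3).
5. Ring order: carbocycle on the arene (step 7) → oxetanone (step 3) → 1,2-dioxane (step 5) → diene ring by Birch (step 10) → exocyclic alkene last (step 14).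

Assumption: O-trimethylsilylquinidine is taken as the pseudoenantiomeric catalyst that gives the (3S,4R) lactone 8 (the quinine analogue gives its mirror image).

**Step 1**
Reactants: 1 2-methylbut-1-en-3-yne; 2 oxirane
Product: 4 4-methylidenehex-5-yn-1-ol, via dipotassium dianion 3 (not isolated)
Conditions: n-BuLi (2.1 equiv), KOtBu (2.1 equiv), THF–hexane, −75 to −20 °C; then 2, −60 to 0 °C; H2O
Reagents that add atoms: none
Why: Schlosser-base double metalation removes the acetylenic and one allylic hydrogen to give a symmetrical 2-ethynylallyl dianion whose allylic carbon, the more nucleophilic site, opens the epoxide (SN2 epoxide alkylation), so no regio- or stereochemical issue arises.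

**Step 2**
Reactants: 4 4-methylidenehex-5-yn-1-ol
Product: 5 4-methylidenehex-5-ynal
Conditions: TEMPO (10 mol %), PhI(OAc)2 (1.1 equiv), CH2Cl2, 23 °C
Reagents that add atoms: none
Why: TEMPO/PhI(OAc)2 oxoammonium oxidation takes the primary alcohol to the aldehyde without over-oxidation or attack on the enyne.

**Step 3**
Reactants: 5 4-methylidenehex-5-ynal; 6 propanoyl chloride
Product: 8 (3S,4R)-3-methyl-4-(3-methylidenepent-4-yn-1-yl)oxetan-2-one, via methylketene 7 (not isolated)
Conditions: O-trimethylsilylquinidine (10 mol %), LiClO4 (0.5 equiv), i-Pr2NEt (2.5 equiv), CH2Cl2–Et2O, −78 °C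
Reagents that add atoms: none
Why: Nelson acyl halide–aldehyde cyclocondensation (alkaloid-catalysed asymmetric ketene–aldehyde [2+2]) adds the alkaloid-bound enolate of methylketene to the lithium-activated aldehyde through a closed transition state, giving the cis lactone in which C2 already has its final (S) sense and C3 carries oxygen on the face that the SN2 step 5 will invert.

**Step 4 (key step)**
Reactants: 8 (3S,4R)-3-methyl-4-(3-methylidenepent-4-yn-1-yl)oxetan-2-one
Product: 9 (3S,4R)-3-methyl-4-{3-methyl-3-[(triethylsilyl)peroxy]pent-4-yn-1-yl}oxetan-2-one (1:1 at the peroxide carbon)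
Conditions: Co(acac)2 (10 mol %), Et3SiH (2.5 equiv), O2 (1 atm), ClCH2CH2Cl, 23 °C
Reagents that add atoms: dioxygen O=O; triethylsilane CC[SiH](CC)CC
Why: Proposed new method: cobalt hydride transfers a hydrogen atom to the CH2 terminus of the 1,3-enyne (the only alkene present), the tertiary propargylic radical captures O2 at the propargylic carbon and the trivalent cobalt alkylperoxide is silylated by Et3SiH, which forges the C6–O bond in a radical chain without touching the β-lactone or the terminal alkyne, the new centre being formed without control and corrected in step 6; closest known chemistry is the Isayama–Mukaiyama hydroperoxysilylation of 1,1-disubstituted alkenes and the Mukaiyama hydration of 2-substituted 1,3-enynes.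

**Step 5**
Reactants: 9 (3S,4R)-3-methyl-4-{3-methyl-3-[(triethylsilyl)peroxy]pent-4-yn-1-yl}oxetan-2-one
Product: 12 methyl (2S)-2-[(3S)-6-ethynyl-6-methyl-1,2-dioxan-3-yl]propanoate (both C6 epimers), via ammonium peroxide 10 (not isolated), via ammonium carboxylate 11 (not isolated)
Conditions: Bu4NF (1.1 equiv), THF, −40 to 0 °C; then MeI (3 equiv), 23 °C
Reagents that add atoms: iodomethane CI
Why: Proposed new method: fluoride unmasks the tertiary peroxide anion, which opens the strained β-lactone by 6-exo-tet SN2 attack at its oxygen-bearing carbon (alkyl–oxygen cleavage) with clean inversion to give the (3S) centre and the 2,3-anti carboxylate that MeI esterifies; closest known chemistry is the intramolecular alkylation of hydroperoxides by secondary sulfonates and the SN2 opening of β-lactones at the β-carbon by heteroatom nucleophiles.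

**Step 6**
Reactants: 12 methyl (2S)-2-[(3S)-6-ethynyl-6-methyl-1,2-dioxan-3-yl]propanoate (both C6 epimers)
Product: 13 methyl (2S)-2-[(3S,6R)-6-ethynyl-6-methyl-1,2-dioxan-3-yl]propanoate
Conditions: TfOH (5 mol %), CH2Cl2, −40 to −20 °C; NaHCO3; minor epimer re-subjected
Reagents that add atoms: none
Why: Proposed new method: the protonated tertiary propargylic peroxide ionises at C6 (SN1), the propargylic cation is recaptured by the pendant hydroperoxide, and the system settles on the chair that keeps the propanoate arm and the methyl group equatorial and puts the slim ethynyl group axial (A value about 0.4 against 1.7 kcal/mol for methyl), which is the 3,6-cis (6R) epimer, expected in about 4–6:1; closest known chemistry is the acid-catalysed exchange of tertiary alkyl peroxides and the Lewis-acid substitution of tertiary propargylic ethers.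

**Step 7**
Reactants: 14 bromobenzene; 15 5,5-dimethyloxolan-2-one
Product: 17 7-bromo-4,4-dimethyl-3,4-dihydronaphthalen-1(2H)-one, via aryl acid 16 (not isolated)
Conditions: AlCl3 (3 equiv), 14 (5 equiv, also solvent), 23 then 95 °C
Reagents that add atoms: none
Why: One-pot Friedel–Crafts alkylation–acylation in which AlCl3 ionises the lactone to the tertiary cation that alkylates bromobenzene para to bromine, after which the acid 16 acylates the ring ortho to the new alkyl group (Haworth-type closure), fixing bromine para to the ring carbon that carries the gem-dimethyl carbon.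

**Step 8**
Reactants: 17 7-bromo-4,4-dimethyl-3,4-dihydronaphthalen-1(2H)-one
Product: 18 6-bromo-1,1-dimethyl-1,2,3,4-tetrahydronaphthalene
Conditions: Et3SiH (2.5 equiv), CF3CO2H, 55 °C
Reagents that add atoms: none
Why: Ionic hydrogenation reduces the aryl ketone through the benzylic cation to the methylene group and leaves the aryl bromide untouched.

**Step 9**
Reactants: 18 6-bromo-1,1-dimethyl-1,2,3,4-tetrahydronaphthalene
Product: 20 (5,5-dimethyl-5,6,7,8-tetrahydronaphthalen-2-yl)methanol, via aryllithium 19 (not isolated)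
Conditions: n-BuLi (1.1 equiv), THF, −78 °C; then (CH2O)n, −78 to 23 °C; H2O
Reagents that add atoms: formaldehyde (as paraformaldehyde) C=O
Why: Bromine–lithium exchange followed by hydroxymethylation of the aryllithium installs the future C9 para to the ring carbon that carries the gem-dimethyl carbon.

**Step 10**
Reactants: 20 (5,5-dimethyl-5,6,7,8-tetrahydronaphthalen-2-yl)methanol
Product: 21 (5,5-dimethyl-1,4,5,6,7,8-hexahydronaphthalen-2-yl)methanol
Conditions: Li (6 equiv), NH3(l)–THF, t-BuOH (4 equiv), −78 to −33 °C; NH4Cl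
Reagents that add atoms: none
Why: Birch reduction of the lithium benzyl alkoxide (which resists benzylic hydrogenolysis) protonates the two unsubstituted para-related ring carbons C1 and C4, so all three carbon substituents stay on sp2 carbons and the C2=C3 and C4a=C8a alkenes are placed without ambiguity.

**Step 11**
Reactants: 21 (5,5-dimethyl-1,4,5,6,7,8-hexahydronaphthalen-2-yl)methanol
Product: 22 5,5-dimethyl-1,4,5,6,7,8-hexahydronaphthalene-2-carbaldehyde
Conditions: TEMPO (10 mol %), PhI(OAc)2 (1.1 equiv), CH2Cl2, 0 °C; used at once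
Reagents that add atoms: none
Why: TEMPO/PhI(OAc)2 oxidation of the allylic alcohol to the enal is fast and base-free, which keeps the 1,4-diene from moving into conjugation or aromatising.

**Step 12**
Reactants: 13 methyl (2S)-2-[(3S,6R)-6-ethynyl-6-methyl-1,2-dioxan-3-yl]propanoate; 22 5,5-dimethyl-1,4,5,6,7,8-hexahydronaphthalene-2-carbaldehyde
Product: 24 methyl (2S)-2-[(3S,6R)-6-[3-(5,5-dimethyl-1,4,5,6,7,8-hexahydronaphthalen-2-yl)-3-hydroxyprop-1-yn-1-yl]-6-methyl-1,2-dioxan-3-yl]propanoate (both carbinol epimers), via alkynylzinc triflate 23 (not isolated)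
Conditions: Zn(OTf)2 (1.5 equiv), Et3N (1.6 equiv), toluene, 23–40 °C
Reagents that add atoms: none
Why: Carreira-type zinc alkynylide 1,2-addition, in which Zn(OTf)2/Et3N metalates the terminal alkyne under conditions too mild to open the β-peroxy ester and the alkynylzinc adds to the enal carbonyl, the carbinol centre forming as both epimers and being removed in step 14.

**Step 13**
Reactants: 24 methyl (2S)-2-[(3S,6R)-6-[3-(5,5-dimethyl-1,4,5,6,7,8-hexahydronaphthalen-2-yl)-3-hydroxyprop-1-yn-1-yl]-6-methyl-1,2-dioxan-3-yl]propanoate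
Product: 26 methyl (2S)-2-[(3S,6S)-6-[3-(5,5-dimethyl-1,4,5,6,7,8-hexahydronaphthalen-2-yl)-3-hydroxypropyl]-6-methyl-1,2-dioxan-3-yl]propanoate (both carbinol epimers), via cis-alkene 25 (not isolated)
Conditions: 2-nitrobenzenesulfonohydrazide (6 equiv, in portions), Et3N (12 equiv), CH2Cl2, 23 °C
Reagents that add atoms: none
Why: Diimide reduction transfers hydrogen by a concerted syn pathway that leaves the O–O bond alone, and it reduces the disubstituted alkyne and the strained cis-alkene 25 well over ten times faster than the trisubstituted and tetrasubstituted ring alkenes (the C6 descriptor changes from R to S by priority only).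

**Step 14**
Reactants: 26 methyl (2S)-2-[(3S,6S)-6-[3-(5,5-dimethyl-1,4,5,6,7,8-hexahydronaphthalen-2-yl)-3-hydroxypropyl]-6-methyl-1,2-dioxan-3-yl]propanoate
Product: 29 methyl (2S)-2-[(3S,6S)-6-{3-[(2Z)-5,5-dimethyl-3,4,5,6,7,8-hexahydronaphthalen-2(1H)-ylidene]propyl}-6-methyl-1,2-dioxan-3-yl]propanoate, via sulfonylhydrazine 27 (not isolated), via allylic diazene 28 (not isolated)
Conditions: PPh3 (2 equiv), diethyl azodicarboxylate (2 equiv), 2-nitrobenzenesulfonohydrazide (2 equiv), THF, −30 °C; then 23 °C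
Reagents that add atoms: none
Why: Myers reductive 1,3-transposition, in which Mitsunobu N-alkylation of the sulfonohydrazide, loss of sulfinic acid to the monoalkyl diazene and a six-membered retro-ene loss of N2 deliver hydrogen to C3 and create the exocyclic alkene, and because the chain sits pseudo-equatorial in that transition state it ends trans to C3 and cis to C1, which is the Z isomer.

**Step 15**
Reactants: 29 methyl (2S)-2-[(3S,6S)-6-{3-[(2Z)-5,5-dimethyl-3,4,5,6,7,8-hexahydronaphthalen-2(1H)-ylidene]propyl}-6-methyl-1,2-dioxan-3-yl]propanoate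
Product: 30 (2S)-2-[(3S,6S)-6-{3-[(2Z)-5,5-dimethyl-3,4,5,6,7,8-hexahydronaphthalen-2(1H)-ylidene]propyl}-6-methyl-1,2-dioxan-3-yl]propanoic acid
Conditions: LiOH (3 equiv), THF–H2O (3:1), 0 °C; then HCl (aq.) to pH 4
Reagents that add atoms: lithium hydroxide [Li+].[OH-]
Why: Saponification at 0 °C proceeds by acyl attack of hydroxide faster than α-deprotonation, so the peroxide ring, the skipped diene and the C2 centre survive and acidification gives the target.

**Compound list**

1 | 2-methylbut-1-en-3-yne | C=C(C)C#C | starting material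
2 | oxirane | C1CO1 | starting material
3 | dipotassium dianion of 1 (2-ethynylallyl anion and acetylide) | [CH2-]C(=C)C#[C-].[K+].[K+] | intermediate (not isolated)
4 | 4-methylidenehex-5-yn-1-ol | C=C(CCCO)C#C | intermediate
5 | 4-methylidenehex-5-ynal | C=C(CCC=O)C#C | intermediate
6 | propanoyl chloride | CCC(=O)Cl | starting material
7 | methylketene (prop-1-en-1-one) | CC=C=O | intermediate (not isolated)
8 | (3S,4R)-3-methyl-4-(3-methylidenepent-4-yn-1-yl)oxetan-2-one | C[C@@H]1C(=O)O[C@@H]1CCC(=C)C#C | intermediate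
9 | (3S,4R)-3-methyl-4-{3-methyl-3-[(triethylsilyl)peroxy]pent-4-yn-1-yl}oxetan-2-one, 1:1 at the peroxide carbon | C[C@@H]1C(=O)O[C@@H]1CCC(C)(OO[Si](CC)(CC)CC)C#C | intermediate
10 | tetrabutylammonium salt of the desilylated peroxide anion of 9 | C[C@@H]1C(=O)O[C@@H]1CCC(C)(O[O-])C#C.CCCC[N+](CCCC)(CCCC)CCCC | intermediate (not isolated)
11 | tetrabutylammonium (2S)-2-[(3S)-6-ethynyl-6-methyl-1,2-dioxan-3-yl]propanoate, both C6 epimers | C[C@H](C(=O)[O-])[C@@H]1CCC(C)(C#C)OO1.CCCC[N+](CCCC)(CCCC)CCCC | intermediate (not isolated)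
12 | methyl (2S)-2-[(3S)-6-ethynyl-6-methyl-1,2-dioxan-3-yl]propanoate, both C6 epimers | C[C@H](C(=O)OC)[C@@H]1CCC(C)(C#C)OO1 | intermediate
13 | methyl (2S)-2-[(3S,6R)-6-ethynyl-6-methyl-1,2-dioxan-3-yl]propanoate (ethynyl cis to the propanoate arm) | C[C@H](C(=O)OC)[C@@H]1CC[C@](C)(C#C)OO1 | intermediate
14 | bromobenzene | Brc1ccccc1 | starting material
15 | 5,5-dimethyloxolan-2-one | CC1(C)CCC(=O)O1 | starting material
16 | 4-(4-bromophenyl)-4-methylpentanoic acid | CC(C)(CCC(=O)O)c1ccc(Br)cc1 | intermediate (not isolated)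
17 | 7-bromo-4,4-dimethyl-3,4-dihydronaphthalen-1(2H)-one | CC1(C)CCC(=O)c2cc(Br)ccc21 | intermediate
18 | 6-bromo-1,1-dimethyl-1,2,3,4-tetrahydronaphthalene | CC1(C)CCCc2cc(Br)ccc21 | intermediate
19 | (5,5-dimethyl-5,6,7,8-tetrahydronaphthalen-2-yl)lithium | CC1(C)CCCc2cc([Li])ccc21 | intermediate (not isolated)
20 | (5,5-dimethyl-5,6,7,8-tetrahydronaphthalen-2-yl)methanol | CC1(C)CCCc2cc(CO)ccc21 | intermediate
21 | (5,5-dimethyl-1,4,5,6,7,8-hexahydronaphthalen-2-yl)methanol | OCC1=CCC2=C(C1)CCCC2(C)C | intermediate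
22 | 5,5-dimethyl-1,4,5,6,7,8-hexahydronaphthalene-2-carbaldehyde | O=CC1=CCC2=C(C1)CCCC2(C)C | intermediate
23 | alkynylzinc triflate of 13 | C[C@H](C(=O)OC)[C@@H]1CC[C@](C)(C#C[Zn]OS(=O)(=O)C(F)(F)F)OO1 | intermediate (not isolated)
24 | methyl (2S)-2-[(3S,6R)-6-[3-(5,5-dimethyl-1,4,5,6,7,8-hexahydronaphthalen-2-yl)-3-hydroxyprop-1-yn-1-yl]-6-methyl-1,2-dioxan-3-yl]propanoate, both carbinol epimers | C[C@H](C(=O)OC)[C@@H]1CC[C@](C)(C#CC(O)C2=CCC3=C(C2)CCCC3(C)C)OO1 | intermediate
25 | methyl (2S)-2-[(3S,6R)-6-[(1Z)-3-(5,5-dimethyl-1,4,5,6,7,8-hexahydronaphthalen-2-yl)-3-hydroxyprop-1-en-1-yl]-6-methyl-1,2-dioxan-3-yl]propanoate | C[C@H](C(=O)OC)[C@@H]1CC[C@](C)(/C=C\C(O)C2=CCC3=C(C2)CCCC3(C)C)OO1 | intermediate (not isolated)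
26 | methyl (2S)-2-[(3S,6S)-6-[3-(5,5-dimethyl-1,4,5,6,7,8-hexahydronaphthalen-2-yl)-3-hydroxypropyl]-6-methyl-1,2-dioxan-3-yl]propanoate, both carbinol epimers | C[C@H](C(=O)OC)[C@@H]1CC[C@](C)(CCC(O)C2=CCC3=C(C2)CCCC3(C)C)OO1 | intermediate
27 | N-alkyl-N-(2-nitrobenzenesulfonyl)hydrazine from 26 (hydrazine nitrogen on the former carbinol carbon) | C[C@H](C(=O)OC)[C@@H]1CC[C@](C)(CCC(N(N)S(=O)(=O)c4ccccc4[N+](=O)[O-])C2=CCC3=C(C2)CCCC3(C)C)OO1 | intermediate (not isolated)
28 | allylic monoalkyl diazene from 27 | C[C@H](C(=O)OC)[C@@H]1CC[C@](C)(CCC(N=N)C2=CCC3=C(C2)CCCC3(C)C)OO1 | intermediate (not isolated)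
29 | methyl (2S)-2-[(3S,6S)-6-{3-[(2Z)-5,5-dimethyl-3,4,5,6,7,8-hexahydronaphthalen-2(1H)-ylidene]propyl}-6-methyl-1,2-dioxan-3-yl]propanoate | C[C@H](C(=O)OC)[C@@H]1CC[C@](C)(CC/C=C2/CCC3=C(CCCC3(C)C)C2)OO1 | intermediate
30 | (2S)-2-[(3S,6S)-6-{3-[(2Z)-5,5-dimethyl-3,4,5,6,7,8-hexahydronaphthalen-2(1H)-ylidene]propyl}-6-methyl-1,2-dioxan-3-yl]propanoic acid | C[C@H](C(=O)O)[C@@H]1CC[C@](C)(CC/C=C2/CCC3=C(CCCC3(C)C)C2)OO1 | target

**Totals**

Total step count: 15. Longest linear sequence: 10 (steps 1–6, then 12–15); the ring branch (steps 7–11) is 5 steps.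

**Steps most likely to fail, with fallbacks**

Step 6 (acid-mediated correction of C6). The ionisation may be outrun by decomposition of the peroxide, or the equilibrium ratio may be lower than estimated. Fallback: set out from 12 and rejoin at 13 without any equilibration. The two C6 epimers are diastereomers and are separated by preparative HPLC on silica. Compound 13 goes on, and the unwanted epimer methyl (2S)-2-[(3S,6S)-6-ethynyl-6-methyl-1,2-dioxan-3-yl]propanoate F7 is set aside, at the cost of about half the material.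

Step 5 (peroxide anion opening of the β-lactone). Acyl attack or elimination of the lactone could compete. Fallback: set out from lactone 8 and rejoin at 12 through a sulfonate displacement. LiBH4 reduces 8 to (2R,3R)-2-methyl-6-methylideneoct-7-yne-1,3-diol F1. TBSCl/imidazole silylates the primary hydroxyl to give (2R,3R)-1-{[tert-butyl(dimethyl)silyl]oxy}-2-methyl-6-methylideneoct-7-yn-3-ol F2, and MsCl/Et3N gives the secondary mesylate (2R,3R)-1-{[tert-butyl(dimethyl)silyl]oxy}-2-methyl-6-methylideneoct-7-yn-3-yl methanesulfonate F3. The step 4 conditions convert the enyne into the silyl peroxide (2R,3R)-1-{[tert-butyl(dimethyl)silyl]oxy}-2,6-dimethyl-6-[(triethylsilyl)peroxy]oct-7-yn-3-yl methanesulfonate F4. Bu4NF followed by KOtBu/18-crown-6 removes both silyl groups and closes the dioxane by 6-exo displacement of the mesylate with inversion, giving (2R)-2-[(3S)-6-ethynyl-6-methyl-1,2-dioxan-3-yl]propan-1-ol F5. TEMPO/PhI(OAc)2 in wet MeCN gives (2S)-2-[(3S)-6-ethynyl-6-methyl-1,2-dioxan-3-yl]propanoic acid F6, and Me3SiCHN2 returns 12.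

Step 12 (alkynylation of the labile dienal). The enal may conjugate or aromatise before the slow zinc alkynylide addition. Fallback: set out from 13 and 22 and rejoin at 24 through an acyl coupling. Pinnick oxidation (NaClO2, NaH2PO4, 2-methylbut-2-ene) of 22 gives 5,5-dimethyl-1,4,5,6,7,8-hexahydronaphthalene-2-carboxylic acid F8, and oxalyl chloride gives 5,5-dimethyl-1,4,5,6,7,8-hexahydronaphthalene-2-carbonyl chloride F9. Acyl Sonogashira coupling with 13 (PdCl2(PPh3)2, CuI, Et3N, THF, 23 °C) gives the ynone methyl (2S)-2-[(3S,6R)-6-[3-(5,5-dimethyl-1,4,5,6,7,8-hexahydronaphthalen-2-yl)-3-oxoprop-1-yn-1-yl]-6-methyl-1,2-dioxan-3-yl]propanoate F10. Luche 1,2-reduction (NaBH4, CeCl3, MeOH, −40 °C) returns 24.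

**Further compounds**

F1 | step 5 | (2R,3R)-2-methyl-6-methylideneoct-7-yne-1,3-diol | C[C@H](CO)[C@H](O)CCC(=C)C#C
F2 | step 5 | (2R,3R)-1-{[tert-butyl(dimethyl)silyl]oxy}-2-methyl-6-methylideneoct-7-yn-3-ol | C[C@H](CO[Si](C)(C)C(C)(C)C)[C@H](O)CCC(=C)C#C
F3 | step 5 | (2R,3R)-1-{[tert-butyl(dimethyl)silyl]oxy}-2-methyl-6-methylideneoct-7-yn-3-yl methanesulfonate | C[C@H](CO[Si](C)(C)C(C)(C)C)[C@H](OS(C)(=O)=O)CCC(=C)C#C
F4 | step 5 | (2R,3R)-1-{[tert-butyl(dimethyl)silyl]oxy}-2,6-dimethyl-6-[(triethylsilyl)peroxy]oct-7-yn-3-yl methanesulfonate, both C6 epimers | C[C@H](CO[Si](C)(C)C(C)(C)C)[C@H](OS(C)(=O)=O)CCC(C)(OO[Si](CC)(CC)CC)C#C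
F5 | step 5 | (2R)-2-[(3S)-6-ethynyl-6-methyl-1,2-dioxan-3-yl]propan-1-ol, both C6 epimers | C[C@H](CO)[C@@H]1CCC(C)(C#C)OO1
F6 | step 5 | (2S)-2-[(3S)-6-ethynyl-6-methyl-1,2-dioxan-3-yl]propanoic acid, both C6 epimers | C[C@H](C(=O)O)[C@@H]1CCC(C)(C#C)OO1
F7 | step 6 | methyl (2S)-2-[(3S,6S)-6-ethynyl-6-methyl-1,2-dioxan-3-yl]propanoate | C[C@H](C(=O)OC)[C@@H]1CC[C@@](C)(C#C)OO1
F8 | step 12 | 5,5-dimethyl-1,4,5,6,7,8-hexahydronaphthalene-2-carboxylic acid | OC(=O)C1=CCC2=C(C1)CCCC2(C)C
F9 | step 12 | 5,5-dimethyl-1,4,5,6,7,8-hexahydronaphthalene-2-carbonyl chloride | ClC(=O)C1=CCC2=C(C1)CCCC2(C)C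
F10 | step 12 | methyl (2S)-2-[(3S,6R)-6-[3-(5,5-dimethyl-1,4,5,6,7,8-hexahydronaphthalen-2-yl)-3-oxoprop-1-yn-1-yl]-6-methyl-1,2-dioxan-3-yl]propanoate | C[C@H](C(=O)OC)[C@@H]1CC[C@](C)(C#CC(=O)C2=CCC3=C(C2)CCCC3(C)C)OO1
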